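(Readings and results were generated by integration for an exercise; scatter was added.)

E, the complex with two exchanges, is what you want from this flask. Each exchange uses one Z and frees one J, so count Z against X. The Z charged over the X charged, 3.00 here, is the exchange budget, in exchanges per X.

| flask | X | Z | J | remark | time |
|---|---|---|---|---|---|
| epsilon | 0.080 M | 0.48 M | 0.80 M | run made earlier |  |
| zeta | 0.32 M | 0.48 M | 0.80 M | run made earlier |  |
| flask | 0.16 M | 0.480 M | 0.800 M |  | 8.0 d |

| run | time / d | E / % | L / % | X / % |
|---|---|---|---|---|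
| epsilon | 2.50 | 5 | 93 | 0 |
| epsilon | 5.00 | 0 | 98 | 3 |
| epsilon | 8.00 | 0 | 100 | 0 |
| epsilon | 10.0 | 1 | 99 | 0 |
| zeta | 2.50 | 22 | 23 | 27 |
| zeta | 5.00 | 23 | 24 | 30 |
| zeta | 8.00 | 20 | 24 | 25 |
| zeta | 10.0 | 23 | 29 | 27 |

(each reading ± 2 percentage points)
- steps that have been proposed: X + Z -> J + D; D + Z -> J + E; E + Z -> J + L; Z <-> G
* equivalents of Z to X, everything else as given, that leave most E at 8.0 d
* the amount of E then, in percent of the X charged
* the amount of E with the amounts as given

The epsilon run reads X at 0% by 2.50 d, earlier than 8.0 d, so in this reckoning you take the time as long enough and count Z. The zeta run has a budget of 1.50. Its readings at 8.00 d, with D taken by closure, show 1.43 exchanges per X, so a share of 0.953, nearly all, went into exchanges in that run, a figure that carries the scatter of the readings. Carrying that share over, your own reckoning for this flask is 2.86 exchanges per X. This gives a mean, not E itself.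

The forecast, holding that “Z is just stoichiometric, leaving a small tail”, gives 14% of E, and a best 25% at 2.1 equiv.

The flask gives 8.95% of E, and a best 22.1% at 1.73 equiv.

    X + Z → J + D (k = 0.00620 M⁻¹ min⁻¹)
    D + Z → J + E (k = 0.00890 M⁻¹ min⁻¹)
    E + Z → J + L (k = 0.00980 M⁻¹ min⁻¹)
    Z ⇌ G (K = 1.50, k = 1.70 × 10⁻⁴ min⁻¹)

In the flask at 8.00 d the J gained shows 2.71 exchanges per X, below your 2.86, while G holds 0.222 Z per X. In a neighbouring flask with 0.27 M of X, the budget is 1.78, and the zeta share predicts 1.70 exchanges per X. In that neighbouring flask at 8.00 d J shows 1.72, Z, the limiting reagent, stands at 0.207% of its charge, and E at 22.0%.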